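**Retrosynthetic overview**

1. Last disconnection: the C5–propenyl bond (Suzuki–Miyaura coupling). C5 carries bromine until the end, because a propenylarene would act as a dienophile towards the quinone methide and would not tolerate the acidic sulfone formation.
2. Key disconnection: in dihydrofuran ring B, C2 is the single carbon bonded to both O1 and C3, and it bears ring C (3,4,5-trimethoxyphenyl). Cutting O1–C2 and C2–C3 together gives a (4+1) annulation between the O1–C7a–C3a–C3 heterodiene of an ortho-quinone methide of ring A and a 3,4,5-trimethoxybenzylidene carried by a chiral sulfonium ylide.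
3. The quinone methide is released by base from a 2-(1-tosylethyl)phenol, two steps from 5-bromo-2-hydroxy-3-methoxybenzaldehyde. The ylide comes from the twofold-symmetric (2R,5R)-2,5-dimethylthiolane, two steps from (2S,5S)-hexane-2,5-diol, and 3,4,5-trimethoxybenzyl bromide.
4. Ring order: rings A and C are bought; the thiolane ring of the auxiliary is made in step 4 and released again in step 6; ring B, with both stereocentres (C2 and C3), is closed in step 6.

Key step: step 6

Remark: the sulfonium salt is carried as its tetrafluoroborate, not the bromide, because bromide can attack the electron-rich benzylic carbon and reverse the S-alkylation. The sense of induction is assumed to follow that of benzylidene transfer from this thiolane to aldehydes; if it proves opposite, the antipodal diol serves in the same way.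

**Route**

Step 1
Reactants: 1 5-bromo-2-hydroxy-3-methoxybenzaldehyde
Product: 2 rac-4-bromo-2-(1-hydroxyethyl)-6-methoxyphenol
Conditions: MeMgBr (2.5 equiv), THF, 0 °C to rt; aq. NH4Cl
Reagents that add atoms: methylmagnesium bromide, C[Mg]Br
Why: Grignard 1,2-addition to the aldehyde, in which the first equivalent of MeMgBr only deprotonates the phenol and the aryl bromide is inert to an alkyl Grignard reagent at this temperature; the new carbinol centre forms as a racemate, which is acceptable because it becomes trigonal in step 6.

Step 2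
Reactants: 2 rac-4-bromo-2-(1-hydroxyethyl)-6-methoxyphenol
Product: 3 rac-4-bromo-2-methoxy-6-[1-(4-methylphenylsulfonyl)ethyl]phenol
Conditions: p-TolSO2H (1.5 equiv), p-TsOH·H2O (10 mol%), CH2Cl2, rt
Reagents that add atoms: p-toluenesulfinic acid, Cc1ccc(S(=O)O)cc1
Why: Acid-catalysed SN1-type substitution of an ortho-hydroxybenzylic alcohol, in which ionisation gives the protonated quinone methide and p-toluenesulfinic acid captures it at sulfur to give the stable sulfone, the standard entry to 2-(1-sulfonylalkyl)phenols.

Step 3
Reactants: 4 (2S,5S)-hexane-2,5-diol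
Product: 5 (2S,5S)-hexane-2,5-diyl dimethanesulfonate
Conditions: MsCl, Et3N, CH2Cl2, 0 °C
Reagents that add atoms: methanesulfonyl chloride, CS(=O)(=O)Cl
Why: Sulfonylation of both secondary alcohols at oxygen (mesylate formation), which does not touch the C–O bonds, so both centres stay S.

Step 4
Reactants: 5 (2S,5S)-hexane-2,5-diyl dimethanesulfonate
Product: 6 (2R,5R)-2,5-dimethylthiolane
Conditions: Na2S·9H2O, DMSO, rt
Reagents that add atoms: sodium sulfide (Na2S·9H2O), [Na+].[Na+].[S-2]
Why: Double SN2 substitution by sulfide, the second one a 5-exo-tet ring closure, inverts both centres and should turn the (2S,5S)-dimesylate into the (2R,5R)-thiolane.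

Step 5
Reactants: 6 (2R,5R)-2,5-dimethylthiolane; 7 3,4,5-trimethoxybenzyl bromide
Product: 8 (2R,5R)-2,5-dimethyl-1-(3,4,5-trimethoxybenzyl)thiolan-1-ium tetrafluoroborate
Conditions: NaBF4 (2 equiv), CH2Cl2/H2O, rt
Reagents that add atoms: sodium tetrafluoroborate, [Na+].F[B-](F)(F)F
Why: SN2 S-alkylation of the sulfide by the benzylic bromide with exchange of bromide for tetrafluoroborate in the two-phase medium, which pulls the equilibrium to the salt; the twofold axis of the thiolane makes both sulfur lone pairs equivalent, so no sulfur stereoisomers arise.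

Step 6
Reactants: 3 rac-4-bromo-2-methoxy-6-[1-(4-methylphenylsulfonyl)ethyl]phenol; 8 (2R,5R)-2,5-dimethyl-1-(3,4,5-trimethoxybenzyl)thiolan-1-ium tetrafluoroborate
Product: 12 (2R,3R)-5-bromo-7-methoxy-3-methyl-2-(3,4,5-trimethoxyphenyl)-2,3-dihydro-1-benzofuran, via ortho-quinone methide 9 (not isolated), via sulfonium ylide 10 (not isolated), via betaine 11 (not isolated)
Conditions: Cs2CO3 (3.5 equiv), MeCN, 0 °C to rt; 3 added slowly to 8 (1.5 equiv) and base
Reagents that add atoms: none
Why: Proposed new method: Cs2CO3 converts 3 into ortho-quinone methide 9 by loss of p-toluenesulfinate and 8 into benzylide 10; the ylide carbon adds to the exocyclic carbon of 9 (C2–C3 bond) with re-aromatisation of ring A to betaine 11, whose phenoxide then displaces the thiolane at the benzylic carbon (O1–C2 bond). The closest known reactions are the base-mediated (4+1) annulation of ortho-quinone methides from 2-(1-sulfonylalkyl)phenols with carbonyl-stabilised sulfonium ylides, which gives trans-2,3-dihydrobenzofurans, and asymmetric benzylidene transfer from 2,5-dimethylthiolanium benzylides to aldehydes. Ring B closes by 5-exo-tet substitution with inversion at C2. C2 is controlled by the twofold-symmetric (2R,5R)-thiolane, which exposes one face of the ylide carbon (the sense of its benzylidene transfer to aldehydes translates into 2R here), and C3 is set in the same C–C bond formation by an open antiperiplanar approach that keeps the trimethoxyphenyl group away from the methyl group and ring A, hence trans. The step needs ylide capture to outrun tautomerisation of 9 to the 2-vinylphenol, which slow addition of 3 to an excess of 8 and the E geometry of 9 (methyl remote from the carbonyl oxygen) should secure; the aryl bromide is inert.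

Step 7
Reactants: 12 (2R,3R)-5-bromo-7-methoxy-3-methyl-2-(3,4,5-trimethoxyphenyl)-2,3-dihydro-1-benzofuran; 13 (E)-4,4,5,5-tetramethyl-2-(prop-1-en-1-yl)-1,3,2-dioxaborolane
Product: 14 (2R,3R)-7-methoxy-3-methyl-5-[(E)-prop-1-en-1-yl]-2-(3,4,5-trimethoxyphenyl)-2,3-dihydro-1-benzofuran
Conditions: Pd(OAc)2 (3 mol%), SPhos (6 mol%), K3PO4, toluene/H2O, 80 °C
Reagents that add atoms: none
Why: Suzuki–Miyaura coupling, in which oxidative addition of the unhindered C5 bromide to zerovalent palladium carrying SPhos, transmetalation of the alkenyl boronate and reductive elimination proceed with retention of the E geometry, and the phosphate base does not epimerise C2 or C3.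

**Compound list**

1 | 5-bromo-2-hydroxy-3-methoxybenzaldehyde | COc1cc(Br)cc(C=O)c1O | starting material
2 | rac-4-bromo-2-(1-hydroxyethyl)-6-methoxyphenol | COc1cc(Br)cc(C(C)O)c1O | intermediate
3 | rac-4-bromo-2-methoxy-6-[1-(4-methylphenylsulfonyl)ethyl]phenol | COc1cc(Br)cc(C(C)S(=O)(=O)c2ccc(C)cc2)c1O | intermediate
4 | (2S,5S)-hexane-2,5-diol | C[C@H](O)CC[C@H](C)O | starting material
5 | (2S,5S)-hexane-2,5-diyl dimethanesulfonate | C[C@H](OS(C)(=O)=O)CC[C@H](C)OS(C)(=O)=O | intermediate
6 | (2R,5R)-2,5-dimethylthiolane | C[C@@H]1CC[C@@H](C)S1 | intermediate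
7 | 3,4,5-trimethoxybenzyl bromide | COc1cc(CBr)cc(OC)c1OC | starting material
8 | (2R,5R)-2,5-dimethyl-1-(3,4,5-trimethoxybenzyl)thiolan-1-ium tetrafluoroborate | C[C@@H]1CC[C@@H](C)[S+]1Cc1cc(OC)c(OC)c(OC)c1.F[B-](F)(F)F | intermediate
9 | (6E)-4-bromo-6-ethylidene-2-methoxycyclohexa-2,4-dien-1-one (ortho-quinone methide, drawn as the E isomer expected on steric grounds) | C/C=C1\C=C(Br)C=C(OC)C1=O | intermediate
10 | (2R,5R)-2,5-dimethylthiolan-1-ium-1-yl (3,4,5-trimethoxyphenyl)methanide (sulfonium ylide) | C[C@@H]1CC[C@@H](C)[S+]1[CH-]c1cc(OC)c(OC)c(OC)c1 | intermediate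
11 | 4-bromo-2-[(1S,2R)-1-[(2R,5R)-2,5-dimethylthiolan-1-ium-1-yl]-1-(3,4,5-trimethoxyphenyl)propan-2-yl]-6-methoxyphenolate (betaine) | [O-]c1c(OC)cc(Br)cc1[C@@H](C)[C@@H](c1cc(OC)c(OC)c(OC)c1)[S+]1[C@H](C)CC[C@H]1C | intermediate
12 | (2R,3R)-5-bromo-7-methoxy-3-methyl-2-(3,4,5-trimethoxyphenyl)-2,3-dihydro-1-benzofuran | Brc1cc(OC)c2c(c1)[C@@H](C)[C@H](c1cc(OC)c(OC)c(OC)c1)O2 | intermediate
13 | (E)-4,4,5,5-tetramethyl-2-(prop-1-en-1-yl)-1,3,2-dioxaborolane | C/C=C/B1OC(C)(C)C(C)(C)O1 | starting material
14 | (2R,3R)-7-methoxy-3-methyl-5-[(E)-prop-1-en-1-yl]-2-(3,4,5-trimethoxyphenyl)-2,3-dihydro-1-benzofuran | C/C=C/c1cc(OC)c2c(c1)[C@@H](C)[C@H](c1cc(OC)c(OC)c(OC)c1)O2 | target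

**Step count and risks**

Total step count: 7.
Longest linear sequence: 5 steps (4 → 5 → 6 → 8 → 12 → 14; steps 3, 4, 5, 6 and 7).

Steps most likely to fail:

Step 6 (bears the label). What may go wrong: tautomerisation or oligomerisation of the quinone methide outrunning ylide capture, O-benzylation of the phenoxide by the sulfonium salt, or weak facial discrimination in the conjugate addition. The fallback sets out from 3 and 7 and returns at 12. It uses known reactions only and closes ring B stepwise without a quinone methide.
- The phenol of 3 is capped (MOMCl first, then iPr2NEt, CH2Cl2, 0 °C, so that the phenoxide is trapped before it can expel sulfinate) to give rac-5-bromo-1-methoxy-2-(methoxymethoxy)-3-[1-(4-methylphenylsulfonyl)ethyl]benzene F1.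
- Its α-sulfonyl carbanion (LiN(iPr)2, THF, −78 °C) is alkylated with 7 to give rac-5-bromo-1-methoxy-2-(methoxymethoxy)-3-[2-(4-methylphenylsulfonyl)-1-(3,4,5-trimethoxyphenyl)propan-2-yl]benzene F2.
- KOtBu in THF eliminates p-toluenesulfinate towards the benzylic CH2 and should give 5-bromo-1-methoxy-2-(methoxymethoxy)-3-[(E)-1-(3,4,5-trimethoxyphenyl)prop-1-en-2-yl]benzene F3.
- Asymmetric hydroboration with monoisopinocampheylborane (IpcBH2, the enantiomer that delivers hydrogen to the face giving 2R), then NaOH/H2O2, adds H and OH syn with boron on the less substituted carbon. It should give (1R,2R)-2-[5-bromo-3-methoxy-2-(methoxymethoxy)phenyl]-1-(3,4,5-trimethoxyphenyl)propan-1-ol F4.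
- HCl in MeOH then removes the methoxymethyl group and ionises the 4-alkoxybenzylic alcohol. The phenol closes ring B on the cation anti to the C3 methyl group, which should give trans 12 with C3, set by the hydroboration, untouched.

Step 5. What may go wrong: slow and reversible S-alkylation of the hindered sulfide, with hydrolysis of the benzylic bromide competing in the two-phase medium. The fallback sets out from 6 and returns at 8. It is a dehydrative S-alkylation of 6 with commercial 3,4,5-trimethoxybenzyl alcohol and HBF4·OEt2 (CH2Cl2, 0 °C). The 4-alkoxybenzylic cation is captured by the sulfide and the tetrafluoroborate 8 forms directly, with water as the only by-product. No new compound is made on this path (F0).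

Step 2. What may go wrong: dehydration of the benzylic alcohol to the vinylphenol and oligomerisation of the protonated quinone methide before the weakly nucleophilic sulfinic acid captures it. The fallback sets out from 2 and returns at 3. The same cation is captured by the far more nucleophilic 4-methylbenzenethiol (p-TsOH·H2O cat., CH2Cl2, rt) to give rac-4-bromo-2-methoxy-6-[1-(4-methylphenylsulfanyl)ethyl]phenol F5. S-oxidation with mCPBA (2.2 equiv, CH2Cl2, 0 °C) then gives 3.

**Further compounds**

F1 | step 6 | rac-5-bromo-1-methoxy-2-(methoxymethoxy)-3-[1-(4-methylphenylsulfonyl)ethyl]benzene | COCOc1c(OC)cc(Br)cc1C(C)S(=O)(=O)c1ccc(C)cc1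
F2 | step 6 | rac-5-bromo-1-methoxy-2-(methoxymethoxy)-3-[2-(4-methylphenylsulfonyl)-1-(3,4,5-trimethoxyphenyl)propan-2-yl]benzene | COCOc1c(OC)cc(Br)cc1C(C)(Cc1cc(OC)c(OC)c(OC)c1)S(=O)(=O)c1ccc(C)cc1
F3 | step 6 | 5-bromo-1-methoxy-2-(methoxymethoxy)-3-[(E)-1-(3,4,5-trimethoxyphenyl)prop-1-en-2-yl]benzene | COCOc1c(OC)cc(Br)cc1/C(C)=C/c1cc(OC)c(OC)c(OC)c1
F4 | step 6 | (1R,2R)-2-[5-bromo-3-methoxy-2-(methoxymethoxy)phenyl]-1-(3,4,5-trimethoxyphenyl)propan-1-ol | COCOc1c(OC)cc(Br)cc1[C@@H](C)[C@@H](O)c1cc(OC)c(OC)c(OC)c1
F0 | step 5 | none | none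
F5 | step 2 | rac-4-bromo-2-methoxy-6-[1-(4-methylphenylsulfanyl)ethyl]phenol | COc1cc(Br)cc(C(C)Sc2ccc(C)cc2)c1O
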